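**Retrosynthetic overview**
- The strategy rests on the quaternary carbon attached to C6 of the coumarin benzene ring. It carries two methyl groups and a vinyl group and lies ortho to the C7 hydroxyl, the pattern left when a carbon nucleophile adds to an ortho-quinone methide. One C–CH3 bond and the C–vinyl bond are therefore made in one flask from an acetyl group with two Grignard reagents.
- The benzene ring is bought as 2,4-dihydroxyacetophenone. The pyranone ring is the only ring built and is closed last: C3=C4 by a Z-selective Horner–Wadsworth–Emmons reaction on a C4a aldehyde, then O1–C2 by lactonisation.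
- The C3–C1' bond comes from alkylation of a diaryl phosphonoacetate with the triflate of a nerol-derived bis-epoxy alcohol. C2'/C3' are set by a Sharpless epoxidation and C6' by a Shi epoxidation.
- Ring order: benzene ring (given), the two side-chain oxiranes (in the fragment), pyranone ring (final step).

Key step: step 3

Remark: phosphonate 20 is carried as both epimers at the phosphorus-bearing carbon; this carbon becomes sp2 (C3), so the mixture is of no consequence.

**Route**

Step 1
Reactants: 1 2,4-dihydroxyacetophenone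
Product: 2 1-[4-(tert-butyldimethylsilyloxy)-2-hydroxyphenyl]ethanone
Conditions: TBSCl (1.05 equiv), imidazole, CH2Cl2, 0 °C to rt
Reagents that add atoms: tert-butyldimethylsilyl chloride, CC(C)(C)[Si](C)(C)Cl
Why: Chemoselective O-silylation, because the 2-hydroxyl is held in a hydrogen bond to the acetyl carbonyl and only the 4-hydroxyl reacts with one equivalent of silyl chloride.

Step 2
Reactants: 2 1-[4-(tert-butyldimethylsilyloxy)-2-hydroxyphenyl]ethanone
Product: 3 2-acetyl-5-(tert-butyldimethylsilyloxy)phenyl tert-butyl carbonate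
Conditions: Boc2O, iPr2NEt, 4-(dimethylamino)pyridine (10 mol %), THF, rt
Reagents that add atoms: di-tert-butyl dicarbonate, CC(C)(C)OC(=O)OC(=O)OC(C)(C)C
Why: Nucleophile-catalysed O-acylation turns the chelated phenol into the aryl tert-butyl carbonate that later serves as the transferable leaving group.

Step 3
Reactants: 3 2-acetyl-5-(tert-butyldimethylsilyloxy)phenyl tert-butyl carbonate; 4 methylmagnesium bromide; 5 vinylmagnesium bromide
Product: 9 5-(tert-butyldimethylsilyloxy)-2-(2-methylbut-3-en-2-yl)phenol, via magnesium alkoxide 6 (not isolated), via aryloxide carbonate 7 (not isolated), via ortho-quinone methide 8 (not isolated)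
Conditions: MeMgBr (1.05 equiv), Et2O, −78 °C; then CH2=CHMgBr (3 equiv, THF), −78 to 0 °C; aq NH4Cl
Reagents that add atoms: methylmagnesium bromide, C[Mg]Br; vinylmagnesium bromide, C=C[Mg]Br
Why: MeMgBr adds to the ketone at −78 °C, faster than to the hindered aryl carbonate, to give alkoxide 6, which takes the tert-butoxycarbonyl group from the neighbouring phenol oxygen (7); the freed aryloxide then expels tert-butyl carbonate to give ortho-quinone methide 8 with an exocyclic C(CH3)2 carbon, and CH2=CHMgBr adds to that carbon in 1,4-fashion, the regained aromaticity paying for the quaternary centre. The closest known reaction type is the anionic generation of ortho-quinone methides from ortho-(tert-butoxycarbonyloxy)aryl aldehydes and ketones with organomagnesium reagents and their capture by a second Grignard reagent; capture by a vinyl nucleophile at a fully substituted exocyclic carbon is the demanding variant. No ring is closed and no stereocentre is formed. Regiochemistry is fixed by the substrate: the new carbon sits where the acetyl group was, ortho to the unmasked hydroxyl (future O7) and para to the silyloxy group (future O1). The selectivity needed is conjugate addition ahead of tautomerisation of 8 to the 2-isopropenylphenol; the para silyloxy donor should let 8 form below 0 °C, where the excess vinyl reagent already present can intercept it as it forms.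

Step 4
Reactants: 9 5-(tert-butyldimethylsilyloxy)-2-(2-methylbut-3-en-2-yl)phenol
Product: 10 tert-butyldimethyl{4-(2-methylbut-3-en-2-yl)-3-[tri(propan-2-yl)silyloxy]phenoxy}silane
Conditions: iPr3SiOTf, 2,6-lutidine, CH2Cl2, 0 °C to rt
Reagents that add atoms: triisopropylsilyl trifluoromethanesulfonate, CC(C)[Si](OS(=O)(=O)C(F)(F)F)(C(C)C)C(C)C
Why: O-silylation with a silyl triflate is reactive enough for the phenol next to the quaternary carbon, and lutidine buffers the acid that could otherwise cyclise the phenol onto the vinyl group.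

Step 5
Reactants: 10 tert-butyldimethyl{4-(2-methylbut-3-en-2-yl)-3-[tri(propan-2-yl)silyloxy]phenoxy}silane
Product: 11 4-(2-methylbut-3-en-2-yl)-3-[tri(propan-2-yl)silyloxy]phenol
Conditions: K2CO3, MeOH, 0 °C to rt, stopped at full conversion of 10
Reagents that add atoms: none
Why: Selective base-mediated methanolysis of an aryl silyl ether, since the unhindered tert-butyldimethylsilyl ether should cleave far faster than the triisopropylsilyl ether flanked by the quaternary carbon.

Step 6
Reactants: 11 4-(2-methylbut-3-en-2-yl)-3-[tri(propan-2-yl)silyloxy]phenol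
Product: 13 2-hydroxy-5-(2-methylbut-3-en-2-yl)-4-[tri(propan-2-yl)silyloxy]benzaldehyde, via hydroxymethylphenol 12 (not isolated)
Conditions: MgCl2, Et3N, (CH2O)n, THF, reflux; aq NH4Cl
Reagents that add atoms: formaldehyde (as paraformaldehyde), C=O
Why: Casnati–Skattebøl ortho-formylation: the magnesium phenoxide delivers formaldehyde to the ortho carbon (future C4a), the open site para to the silyloxy group being preferred over the site wedged between the two oxygens, and a second formaldehyde oxidises 12 by hydride transfer.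

Step 7
Reactants: 13 2-hydroxy-5-(2-methylbut-3-en-2-yl)-4-[tri(propan-2-yl)silyloxy]benzaldehyde
Product: 14 2-(tert-butyldimethylsilyloxy)-5-(2-methylbut-3-en-2-yl)-4-[tri(propan-2-yl)silyloxy]benzaldehyde
Conditions: TBSCl, imidazole, DMF, rt
Reagents that add atoms: tert-butyldimethylsilyl chloride, CC(C)(C)[Si](C)(C)Cl
Why: O-silylation of the salicylaldehyde hydroxyl keeps the aldehyde from being deactivated as a phenoxide in the olefination and sets up a fluoride-triggered lactonisation.

Step 8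
Reactants: 15 nerol
Product: 16 [(2S,3R)-3-methyl-3-(4-methylpent-3-en-1-yl)oxiran-2-yl]methanol
Conditions: Ti(OiPr)4 (10 mol %), diethyl (2R,3R)-tartrate (12 mol %), t-BuOOH, 4 Å molecular sieves, CH2Cl2, −20 °C
Reagents that add atoms: tert-butyl hydroperoxide, CC(C)(C)OO
Why: Sharpless asymmetric epoxidation, in which the (2R,3R)-tartrate ligand delivers oxygen to the face giving 2S at the CH carbon, the Z geometry of nerol then fixes 3R, and the remote alkene is untouched because only the allylic alcohol is bound to titanium.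

Step 9
Reactants: 16 [(2S,3R)-3-methyl-3-(4-methylpent-3-en-1-yl)oxiran-2-yl]methanol
Product: 17 [(2S,3R)-3-{2-[(2R)-3,3-dimethyloxiran-2-yl]ethyl}-3-methyloxiran-2-yl]methanol
Conditions: 1,2:4,5-di-O-isopropylidene-β-D-erythro-2,3-hexodiulo-2,6-pyranose (30 mol %), KHSO5 (as 2KHSO5·KHSO4·K2SO4), K2CO3, Bu4NHSO4, Na2B4O7 buffer, MeCN–CH2(OMe)2–H2O, 0 °C
Reagents that add atoms: potassium peroxymonosulfate, [K+].[O-]S(=O)(=O)OO
Why: Shi epoxidation, in which the chiral dioxirane from the D-fructose-derived ketone should give the R epoxide at the terminal trisubstituted alkene through the spiro transition state, under reagent control independent of the distant epoxy alcohol, which should survive the buffered medium at 0 °C.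

Step 10
Reactants: 17 [(2S,3R)-3-{2-[(2R)-3,3-dimethyloxiran-2-yl]ethyl}-3-methyloxiran-2-yl]methanol
Product: 18 [(2S,3R)-3-{2-[(2R)-3,3-dimethyloxiran-2-yl]ethyl}-3-methyloxiran-2-yl]methyl trifluoromethanesulfonate
Conditions: Tf2O, 2,6-lutidine, CH2Cl2, −78 °C; cold aq NaHCO3 wash, crude product used at once
Reagents that add atoms: trifluoromethanesulfonic anhydride, O=S(=O)(OS(=O)(=O)C(F)(F)F)C(F)(F)F
Why: O-sulfonylation of the primary alcohol at −78 °C gives a primary epoxy triflate that can be alkylated at low temperature, and no stereocentre is touched.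

Step 11
Reactants: 18 [(2S,3R)-3-{2-[(2R)-3,3-dimethyloxiran-2-yl]ethyl}-3-methyloxiran-2-yl]methyl trifluoromethanesulfonate; 19 ethyl 2-[bis(2-methylphenoxy)phosphoryl]acetate
Product: 20 ethyl 2-[bis(2-methylphenoxy)phosphoryl]-3-[(2S,3R)-3-{2-[(2R)-3,3-dimethyloxiran-2-yl]ethyl}-3-methyloxiran-2-yl]propanoate
Conditions: 19 (3 equiv), NaH (2.5 equiv), THF, 0 °C; then 18, −78 to −20 °C; AcOH quench
Reagents that add atoms: none
Why: SN2 C-alkylation of the soft phosphonoacetate enolate by the primary triflate, run cold and with excess neutral 19 as proton buffer so that the carbanion of 20 is not present long enough to open the neighbouring oxirane.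

Step 12
Reactants: 20 ethyl 2-[bis(2-methylphenoxy)phosphoryl]-3-[(2S,3R)-3-{2-[(2R)-3,3-dimethyloxiran-2-yl]ethyl}-3-methyloxiran-2-yl]propanoate; 14 2-(tert-butyldimethylsilyloxy)-5-(2-methylbut-3-en-2-yl)-4-[tri(propan-2-yl)silyloxy]benzaldehyde
Product: 21 ethyl (2Z)-3-{2-(tert-butyldimethylsilyloxy)-5-(2-methylbut-3-en-2-yl)-4-[tri(propan-2-yl)silyloxy]phenyl}-2-{[(2S,3R)-3-{2-[(2R)-3,3-dimethyloxiran-2-yl]ethyl}-3-methyloxiran-2-yl]methyl}prop-2-enoate
Conditions: KOtBu added to 20 and 14 in THF at −78 °C, then −78 to 0 °C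
Reagents that add atoms: none
Why: Ando-type Horner–Wadsworth–Emmons olefination, in which the diaryl phosphonate collapses fast from the kinetic adduct to give the Z trisubstituted enoate (aryl cis to the ester), and forming the carbanion in the presence of the aldehyde at low temperature keeps its lifetime short.

Step 13
Reactants: 21 ethyl (2Z)-3-{2-(tert-butyldimethylsilyloxy)-5-(2-methylbut-3-en-2-yl)-4-[tri(propan-2-yl)silyloxy]phenyl}-2-{[(2S,3R)-3-{2-[(2R)-3,3-dimethyloxiran-2-yl]ethyl}-3-methyloxiran-2-yl]methyl}prop-2-enoate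
Product: 23 3-{[(2S,3R)-3-{2-[(2R)-3,3-dimethyloxiran-2-yl]ethyl}-3-methyloxiran-2-yl]methyl}-7-hydroxy-6-(2-methylbut-3-en-2-yl)-2H-chromen-2-one (target), via Z-dihydroxycinnamate ester 22 (not isolated)
Conditions: Bu4NF (2.5 equiv), THF, 0 °C to rt; aq NH4Cl
Reagents that add atoms: none
Why: Fluoride desilylation of both aryl silyl ethers followed by lactonisation (6-exo-trig acyl substitution) of the phenoxide that sits cis to the ester closes the pyranone ring, and the oxiranes should be inert to fluoride and phenoxide at this temperature.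

**Compound list**
1 | 2,4-dihydroxyacetophenone | CC(=O)c1ccc(O)cc1O | starting material
2 | 1-[4-(tert-butyldimethylsilyloxy)-2-hydroxyphenyl]ethanone | CC(=O)c1ccc(O[Si](C)(C)C(C)(C)C)cc1O | intermediate
3 | 2-acetyl-5-(tert-butyldimethylsilyloxy)phenyl tert-butyl carbonate | CC(=O)c1ccc(O[Si](C)(C)C(C)(C)C)cc1OC(=O)OC(C)(C)C | intermediate
4 | methylmagnesium bromide | C[Mg]Br | starting material
5 | vinylmagnesium bromide | C=C[Mg]Br | starting material
6 | bromomagnesium 2-[2-(tert-butoxycarbonyloxy)-4-(tert-butyldimethylsilyloxy)phenyl]propan-2-olate | CC(C)(O[Mg]Br)c1ccc(O[Si](C)(C)C(C)(C)C)cc1OC(=O)OC(C)(C)C | intermediate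
7 | bromomagnesium 2-[2-(tert-butoxycarbonyloxy)propan-2-yl]-5-(tert-butyldimethylsilyloxy)phenolate | CC(C)(OC(=O)OC(C)(C)C)c1ccc(O[Si](C)(C)C(C)(C)C)cc1O[Mg]Br | intermediate
8 | 3-(tert-butyldimethylsilyloxy)-6-(propan-2-ylidene)cyclohexa-2,4-dien-1-one | CC(C)=C1C=CC(O[Si](C)(C)C(C)(C)C)=CC1=O | intermediate
9 | 5-(tert-butyldimethylsilyloxy)-2-(2-methylbut-3-en-2-yl)phenol | C=CC(C)(C)c1ccc(O[Si](C)(C)C(C)(C)C)cc1O | intermediate
10 | tert-butyldimethyl{4-(2-methylbut-3-en-2-yl)-3-[tri(propan-2-yl)silyloxy]phenoxy}silane | C=CC(C)(C)c1ccc(O[Si](C)(C)C(C)(C)C)cc1O[Si](C(C)C)(C(C)C)C(C)C | intermediate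
11 | 4-(2-methylbut-3-en-2-yl)-3-[tri(propan-2-yl)silyloxy]phenol | C=CC(C)(C)c1ccc(O)cc1O[Si](C(C)C)(C(C)C)C(C)C | intermediate
12 | 2-(hydroxymethyl)-4-(2-methylbut-3-en-2-yl)-5-[tri(propan-2-yl)silyloxy]phenol | C=CC(C)(C)c1cc(CO)c(O)cc1O[Si](C(C)C)(C(C)C)C(C)C | intermediate
13 | 2-hydroxy-5-(2-methylbut-3-en-2-yl)-4-[tri(propan-2-yl)silyloxy]benzaldehyde | C=CC(C)(C)c1cc(C=O)c(O)cc1O[Si](C(C)C)(C(C)C)C(C)C | intermediate
14 | 2-(tert-butyldimethylsilyloxy)-5-(2-methylbut-3-en-2-yl)-4-[tri(propan-2-yl)silyloxy]benzaldehyde | C=CC(C)(C)c1cc(C=O)c(O[Si](C)(C)C(C)(C)C)cc1O[Si](C(C)C)(C(C)C)C(C)C | intermediate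
15 | nerol, (2Z)-3,7-dimethylocta-2,6-dien-1-ol | CC(C)=CCC/C(C)=C\CO | starting material
16 | [(2S,3R)-3-methyl-3-(4-methylpent-3-en-1-yl)oxiran-2-yl]methanol | OC[C@@H]1O[C@]1(C)CCC=C(C)C | intermediate
17 | [(2S,3R)-3-{2-[(2R)-3,3-dimethyloxiran-2-yl]ethyl}-3-methyloxiran-2-yl]methanol | OC[C@@H]1O[C@]1(C)CC[C@H]2OC2(C)C | intermediate
18 | [(2S,3R)-3-{2-[(2R)-3,3-dimethyloxiran-2-yl]ethyl}-3-methyloxiran-2-yl]methyl trifluoromethanesulfonate | O=S(=O)(OC[C@@H]1O[C@]1(C)CC[C@H]2OC2(C)C)C(F)(F)F | intermediate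
19 | ethyl 2-[bis(2-methylphenoxy)phosphoryl]acetate | CCOC(=O)CP(=O)(Oc1ccccc1C)Oc1ccccc1C | starting material
20 | ethyl 2-[bis(2-methylphenoxy)phosphoryl]-3-[(2S,3R)-3-{2-[(2R)-3,3-dimethyloxiran-2-yl]ethyl}-3-methyloxiran-2-yl]propanoate (both epimers at C2) | CCOC(=O)C(C[C@@H]1O[C@]1(C)CC[C@H]2OC2(C)C)P(=O)(Oc1ccccc1C)Oc1ccccc1C | intermediate
21 | ethyl (2Z)-3-{2-(tert-butyldimethylsilyloxy)-5-(2-methylbut-3-en-2-yl)-4-[tri(propan-2-yl)silyloxy]phenyl}-2-{[(2S,3R)-3-{2-[(2R)-3,3-dimethyloxiran-2-yl]ethyl}-3-methyloxiran-2-yl]methyl}prop-2-enoate | CCOC(=O)/C(C[C@@H]1O[C@]1(C)CC[C@H]2OC2(C)C)=C\c1cc(C(C)(C)C=C)c(O[Si](C(C)C)(C(C)C)C(C)C)cc1O[Si](C)(C)C(C)(C)C | intermediate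
22 | ethyl (2Z)-3-[2,4-dihydroxy-5-(2-methylbut-3-en-2-yl)phenyl]-2-{[(2S,3R)-3-{2-[(2R)-3,3-dimethyloxiran-2-yl]ethyl}-3-methyloxiran-2-yl]methyl}prop-2-enoate | CCOC(=O)/C(C[C@@H]1O[C@]1(C)CC[C@H]2OC2(C)C)=C\c1cc(C(C)(C)C=C)c(O)cc1O | intermediate
23 | 3-{[(2S,3R)-3-{2-[(2R)-3,3-dimethyloxiran-2-yl]ethyl}-3-methyloxiran-2-yl]methyl}-7-hydroxy-6-(2-methylbut-3-en-2-yl)-2H-chromen-2-one | C=CC(C)(C)c1cc2cc(C[C@@H]3O[C@]3(C)CC[C@H]3OC3(C)C)c(=O)oc2cc1O | target

**Step count**
Total: 13 steps. Longest linear sequence: 9 steps (steps 1–7, 12 and 13); the side-chain branch is steps 8–11.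

**Steps most likely to fail**

1. Step 3. The quinone methide may tautomerise to the 2-isopropenylphenol (1,5-hydrogen shift or deprotonation by the Grignard reagent) before the vinyl reagent adds, or the organomagnesium reagents may attack the carbonate instead of the ketone. The fallback builds the quaternary carbon by enolate methylation and the vinyl group by methylenation. It sets out from 2 and comes back at 10, replacing steps 3 and 4. Silylation of 2 with iPr3SiOTf and 2,6-lutidine should give 1-{4-(tert-butyldimethylsilyloxy)-2-[tri(propan-2-yl)silyloxy]phenyl}ethanone F1. Wittig reaction with Ph3P=CHOMe (from [Ph3PCH2OMe]Cl and KN(SiMe3)2, THF) should give the enol ether tert-butyl{4-(1-methoxyprop-1-en-2-yl)-3-[tri(propan-2-yl)silyloxy]phenoxy}dimethylsilane F2. Brief hydrolysis with dilute HCl in THF at 0 °C should give 2-{4-(tert-butyldimethylsilyloxy)-2-[tri(propan-2-yl)silyloxy]phenyl}propanal F3. C-Methylation with KOtBu and MeI should give 2-{4-(tert-butyldimethylsilyloxy)-2-[tri(propan-2-yl)silyloxy]phenyl}-2-methylpropanal F4. Methylenation with Ph3P=CH2 (from [Ph3PCH3]Br and KOtBu) then gives 10.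

2. Step 11. The phosphonate-stabilised carbanion may open the adjacent oxirane (three-membered ring closure), the enolate may be O-alkylated, or the triflate may decompose before it is alkylated. The fallback postpones the 2',3'-oxirane until no carbanion is needed. It sets out from 15 (with 19 and 14) and comes back at 21, replacing steps 8–12.
   - Acetylation (Ac2O, pyridine) gives neryl acetate F5.
   - Shi epoxidation with the D-fructose-derived ketone of step 9 and KHSO5 should take the 6,7-alkene, the 2,3-alkene being deactivated by the allylic acetate, and give [(2Z)-5-[(2R)-3,3-dimethyloxiran-2-yl]-3-methylpent-2-en-1-yl] acetate F6.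
   - K2CO3 in MeOH gives (2Z)-5-[(2R)-3,3-dimethyloxiran-2-yl]-3-methylpent-2-en-1-ol F7.
   - MsCl and Et3N give the methanesulfonate F8, and LiBr in THF gives (3R)-3-[(3Z)-5-bromo-3-methylpent-3-en-1-yl]-2,2-dimethyloxirane F9.
   - Alkylation of the sodium enolate of 19 gives ethyl (4Z)-2-[bis(2-methylphenoxy)phosphoryl]-7-[(2R)-3,3-dimethyloxiran-2-yl]-5-methylhept-4-enoate F10.
   - Olefination with 14 as in step 12 gives ethyl (2Z)-3-{2-(tert-butyldimethylsilyloxy)-5-(2-methylbut-3-en-2-yl)-4-[tri(propan-2-yl)silyloxy]phenyl}-2-[(2Z)-5-[(2R)-3,3-dimethyloxiran-2-yl]-3-methylpent-2-en-1-yl]prop-2-enoate F11.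
   - Epoxidation of its only electron-rich trisubstituted alkene with KHSO5 and the enantiomeric ketone 1,2:4,5-di-O-isopropylidene-β-L-erythro-2,3-hexodiulo-2,6-pyranose should, by the spiro transition-state model, give the 2S,3R oxirane, that is 21. This last step relies on reagent control at a Z-trisubstituted alkene, which is less secure than the Sharpless step it replaces.

3. Step 12. Z-selectivity may erode with the branched phosphonate and the electron-rich, ortho-disubstituted aldehyde, so that part of the material ends as the E ester, which cannot lactonise. The fallback corrects geometry with light instead of relying on kinetic Z-selection. It sets out from 20 and 14 and comes back at 23. The E ester formed in the olefination, ethyl (2E)-3-{2-(tert-butyldimethylsilyloxy)-5-(2-methylbut-3-en-2-yl)-4-[tri(propan-2-yl)silyloxy]phenyl}-2-{[(2S,3R)-3-{2-[(2R)-3,3-dimethyloxiran-2-yl]ethyl}-3-methyloxiran-2-yl]methyl}prop-2-enoate F12, is desilylated with Bu4NF to ethyl (2E)-3-[2,4-dihydroxy-5-(2-methylbut-3-en-2-yl)phenyl]-2-{[(2S,3R)-3-{2-[(2R)-3,3-dimethyloxiran-2-yl]ethyl}-3-methyloxiran-2-yl]methyl}prop-2-enoate F13. Irradiation at 365 nm in dilute MeCN should isomerise F13 to the Z ester 22, which lactonises to 23; this is the known photoisomerisation–lactonisation of 2-hydroxycinnamates.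

**Further compounds**
F1 | step 3 | 1-{4-(tert-butyldimethylsilyloxy)-2-[tri(propan-2-yl)silyloxy]phenyl}ethanone | CC(=O)c1ccc(O[Si](C)(C)C(C)(C)C)cc1O[Si](C(C)C)(C(C)C)C(C)C
F2 | step 3 | tert-butyl{4-(1-methoxyprop-1-en-2-yl)-3-[tri(propan-2-yl)silyloxy]phenoxy}dimethylsilane (E/Z mixture) | COC=C(C)c1ccc(O[Si](C)(C)C(C)(C)C)cc1O[Si](C(C)C)(C(C)C)C(C)C
F3 | step 3 | 2-{4-(tert-butyldimethylsilyloxy)-2-[tri(propan-2-yl)silyloxy]phenyl}propanal (racemic) | CC(C=O)c1ccc(O[Si](C)(C)C(C)(C)C)cc1O[Si](C(C)C)(C(C)C)C(C)C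
F4 | step 3 | 2-{4-(tert-butyldimethylsilyloxy)-2-[tri(propan-2-yl)silyloxy]phenyl}-2-methylpropanal | CC(C)(C=O)c1ccc(O[Si](C)(C)C(C)(C)C)cc1O[Si](C(C)C)(C(C)C)C(C)C
F5 | step 11 | neryl acetate | CC(C)=CCC/C(C)=C\COC(C)=O
F6 | step 11 | [(2Z)-5-[(2R)-3,3-dimethyloxiran-2-yl]-3-methylpent-2-en-1-yl] acetate | CC(=O)OC/C=C(C)\CC[C@H]1OC1(C)C
F7 | step 11 | (2Z)-5-[(2R)-3,3-dimethyloxiran-2-yl]-3-methylpent-2-en-1-ol | OC/C=C(C)\CC[C@H]1OC1(C)C
F8 | step 11 | [(2Z)-5-[(2R)-3,3-dimethyloxiran-2-yl]-3-methylpent-2-en-1-yl] methanesulfonate | CS(=O)(=O)OC/C=C(C)\CC[C@H]1OC1(C)C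
F9 | step 11 | (3R)-3-[(3Z)-5-bromo-3-methylpent-3-en-1-yl]-2,2-dimethyloxirane | BrC/C=C(C)\CC[C@H]1OC1(C)C
F10 | step 11 | ethyl (4Z)-2-[bis(2-methylphenoxy)phosphoryl]-7-[(2R)-3,3-dimethyloxiran-2-yl]-5-methylhept-4-enoate | CCOC(=O)C(C/C=C(C)\CC[C@H]1OC1(C)C)P(=O)(Oc1ccccc1C)Oc1ccccc1C
F11 | step 11 | ethyl (2Z)-3-{2-(tert-butyldimethylsilyloxy)-5-(2-methylbut-3-en-2-yl)-4-[tri(propan-2-yl)silyloxy]phenyl}-2-[(2Z)-5-[(2R)-3,3-dimethyloxiran-2-yl]-3-methylpent-2-en-1-yl]prop-2-enoate | CCOC(=O)/C(C/C=C(C)\CC[C@H]1OC1(C)C)=C\c1cc(C(C)(C)C=C)c(O[Si](C(C)C)(C(C)C)C(C)C)cc1O[Si](C)(C)C(C)(C)C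
F12 | step 12 | ethyl (2E)-3-{2-(tert-butyldimethylsilyloxy)-5-(2-methylbut-3-en-2-yl)-4-[tri(propan-2-yl)silyloxy]phenyl}-2-{[(2S,3R)-3-{2-[(2R)-3,3-dimethyloxiran-2-yl]ethyl}-3-methyloxiran-2-yl]methyl}prop-2-enoate | CCOC(=O)/C(C[C@@H]1O[C@]1(C)CC[C@H]2OC2(C)C)=C/c1cc(C(C)(C)C=C)c(O[Si](C(C)C)(C(C)C)C(C)C)cc1O[Si](C)(C)C(C)(C)C
F13 | step 12 | ethyl (2E)-3-[2,4-dihydroxy-5-(2-methylbut-3-en-2-yl)phenyl]-2-{[(2S,3R)-3-{2-[(2R)-3,3-dimethyloxiran-2-yl]ethyl}-3-methyloxiran-2-yl]methyl}prop-2-enoate | CCOC(=O)/C(C[C@@H]1O[C@]1(C)CC[C@H]2OC2(C)C)=C/c1cc(C(C)(C)C=C)c(O)cc1O
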